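**Assumption:** (+)-lariciresinol is taken as (7S,8R,8'R), exactly as encoded by the given SMILES. That means aryl trans to CH2OH, and CH2OH cis to the benzyl group on the THF ring. Hydroferulic acid, (S)-4-benzyloxazolidin-2-one, allyl bromide, DDQ and the common reagents are assumed commercial.

## Retrosynthetic overview
- The target comes from its bis-O-allyl ether by Pd(0) deallylation. The phenols are protected as allyl ethers so they survive enolate, oxidative and borohydride chemistry.
- The only ring, the THF, is formed by a bold key step. A DDQ benzylic C–H oxidation of the C2-symmetric (2R,3R)-2,3-bis(arylmethyl)butane-1,4-diol gives a benzylic cation that is trapped by the distal CH2OH (5-ring closure). Both benzylic termini are equivalent, so there is no regiochemistry problem. C7 sets itself trans to C8.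
- C8 and C8' are set together in one operation. An oxidative homocoupling of an Evans sodium enolate joins the two α-carbons with anti-to-benzyl facial control, and reduction removes the auxiliaries.
- The starting materials are hydroferulic acid (as its allyl-protected acid) and (S)-4-benzyloxazolidin-2-one.

## Route

**Step 1**
Reactants: 1 (3-(4-hydroxy-3-methoxyphenyl)propanoic acid, hydroferulic acid)
Product: 2 (allyl 3-(4-allyloxy-3-methoxyphenyl)propanoate)
Conditions: allyl bromide (2.5 equiv), K2CO3 (3 equiv), DMF, 60 °C
Reagents that add atoms: allyl bromide, C=CCBr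
Why: Williamson O-alkylation of the phenolate and carboxylate. It installs a phenol protecting group orthogonal to all later steps, and no stereocentres are involved.

**Step 2**
Reactants: 2
Product: 3 (3-(4-allyloxy-3-methoxyphenyl)propanoic acid)
Conditions: LiOH·H2O, THF/H2O 3:1, rt
Reagents that add atoms: water, O
Why: Saponification of the allyl ester. The aryl allyl ether is inert to hydroxide.

**Step 3**
Reactants: 3; 4 ((S)-4-benzyloxazolidin-2-one)
Product: 5 ((S)-4-benzyl-3-[3-(4-allyloxy-3-methoxyphenyl)propanoyl]oxazolidin-2-one)
Conditions: (a) PivCl, Et3N, THF, −78 → 0 °C; (b) Li salt of 4 (4 + n-BuLi, THF, −78 °C), −78 → 0 °C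
Reagents that add atoms: none (PivCl is lost as pivalate)
Why: Mixed-anhydride N-acylation (Evans acylation) attaches the chiral auxiliary that will control both C8 centres.

**Step 4**
Reactants: 5 (two equivalents, homocoupled)
Product: 6 (bis-imide, (2R,3R)-2,3-bis(4-allyloxy-3-methoxybenzyl)succinyl bis[(S)-4-benzyloxazolidinone])
Conditions: NaHMDS (1.05 equiv), THF, −78 °C, 1 h; then Fe(acac)3 (1.2 equiv), −78 °C → rt
Reagents that add atoms: none (Fe(acac)3 is only the oxidant, and 2 H are lost overall)
Why: Oxidative homocoupling of chelated Z-sodium enolates (Ziegler/Baran-type enolate coupling). Each enolate reacts on the face anti to the C4 benzyl group, which gives (R) at each α-carbon, as in Evans alkylation with an (S)-auxiliary. Facial selectivity p gives RR : meso : SS of about p² : 2p(1−p) : (1−p)², so the minor diastereomers are removed chromatographically and C8 and C8' are set in one step.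

**Step 5**
Reactants: 6
Product: 7 ((2R,3R)-2,3-bis(4-allyloxy-3-methoxybenzyl)butane-1,4-diol); by-product 4 is recovered
Conditions: LiBH4 (4 equiv), MeOH (4 equiv), THF, 0 °C → rt
Reagents that add atoms: none
Why: Exocyclic hydride cleavage of N-acyl oxazolidinones (Penning-type LiBH4 reduction) gives primary alcohols. The stereocentres are not epimerised under these mild conditions, and the allyl ethers are untouched. The CIP priorities (CH2OH > C3 > CH2Ar) keep the descriptors (R,R).

**Step 6**
Reactants: 7
Product: 8 (bis-O-allyl-(+)-lariciresinol)
Conditions: DDQ (1.1 equiv), 4 Å MS, 1,2-dichloroethane, 60 °C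
Reagents that add atoms: none (DDQ only removes 2 H as DDQH2)
Why: Proposed new method: DDQ abstracts hydride from a benzylic CH2 para to an alkoxy group to give a stabilised secondary benzylic cation (the closest known chemistry is DDQ oxidative benzylic C–H etherification and PMB-type oxidation). The pendant CH2OH on the other arm closes the THF ring (O–C9'–C8'–C8–C7). This cyclisation should be stereoselective for the 2,3-trans isomer, because the cis epimer would put the aryl group cis to both ring substituents. The ring-closure is also reversible through benzylic ionisation under the acidic DDQH2 conditions, so equilibration to trans is expected. Using 1.1 equiv DDQ limits over-oxidation to the pinoresinol-type bis-THF. C8 and C8' are unchanged, and the (R,R) descriptors carry over to (8R,8'R) through a cyclic permutation of priorities.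

**Step 7**
Reactants: 8
Product: 9 ((+)-lariciresinol)
Conditions: Pd(PPh3)4 (5 mol%), K2CO3 (3 equiv), MeOH, rt
Reagents that add atoms: none
Why: Pd(0) Tsuji–Trost deallylation of the aryl allyl ethers, with methoxide as the allyl acceptor. The benzylic THF C–O bond, the primary alcohol and the stereocentres are untouched, and no hydrogenolysis is involved.

## Compound list
1 | 3-(4-hydroxy-3-methoxyphenyl)propanoic acid (hydroferulic acid) | COc1cc(CCC(=O)O)ccc1O | starting material
2 | allyl 3-(4-allyloxy-3-methoxyphenyl)propanoate | C=CCOC(=O)CCc1ccc(OCC=C)c(OC)c1 | intermediate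
3 | 3-(4-allyloxy-3-methoxyphenyl)propanoic acid | C=CCOc1ccc(CCC(=O)O)cc1OC | intermediate
4 | (S)-4-benzyloxazolidin-2-one | O=C1N[C@@H](Cc2ccccc2)CO1 | starting material
5 | (S)-4-benzyl-3-[3-(4-allyloxy-3-methoxyphenyl)propanoyl]oxazolidin-2-one | C=CCOc1ccc(CCC(=O)N2[C@@H](Cc3ccccc3)COC2=O)cc1OC | intermediate
6 | (2R,3R)-2,3-bis(4-allyloxy-3-methoxybenzyl)succinyl bis[(S)-4-benzyloxazolidin-2-one] | C=CCOc1ccc(C[C@@H](C(=O)N2[C@@H](Cc3ccccc3)COC2=O)[C@@H](Cc2ccc(OCC=C)c(OC)c2)C(=O)N2[C@@H](Cc3ccccc3)COC2=O)cc1OC | intermediate
7 | (2R,3R)-2,3-bis(4-allyloxy-3-methoxybenzyl)butane-1,4-diol | OC[C@H](Cc1ccc(OCC=C)c(OC)c1)[C@H](CO)Cc1ccc(OCC=C)c(OC)c1 | intermediate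
8 | bis-O-allyl-(+)-lariciresinol | COc1cc(C[C@H]2CO[C@H](c3ccc(OCC=C)c(OC)c3)[C@H]2CO)ccc1OCC=C | intermediate
9 | (+)-lariciresinol | COc1cc(C[C@H]2CO[C@H](c3ccc(O)c(OC)c3)[C@H]2CO)ccc1O | target

## Totals
Total steps: 7. Longest linear sequence: 7 steps, from 1.

## Three steps most likely to fail
1. **Step 6 (DDQ cycloetherification).** Hydride abstraction at a non-heteroatom-activated benzylic CH2 may be sluggish, and over-oxidation to the bis-THF or styrene formation are possible. Fallback: change to a radical 1,5-HAT manifold. Treat 7 with PhI(OAc)2/I2 under visible light (Suárez alkoxy-radical conditions) so the alkoxy radical abstracts the C7–H, and the resulting benzylic radical is oxidised and closed to the THF.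
2. **Step 4 (enolate homocoupling).** The dr may be modest or over-oxidation/chlorination may compete. Fallback: use a stepwise double Evans alkylation. Alkylate 5 with tert-butyl bromoacetate, remove the t-Bu ester and re-attach an auxiliary, then benzylate with 4-allyloxy-3-methoxybenzyl bromide. The auxiliary enantiomer for the second alkylation must be chosen so that the product is the (R,R)-succinate.
3. **Step 5 (bis-imide reduction).** Endocyclic cleavage or incomplete reduction of the hindered 2,3-disubstituted bis-imide is possible. Fallback: remove the auxiliaries first by methanolysis (Mg(OMe)2 or NaOMe/MeOH) to give dimethyl (2R,3R)-2,3-bis(arylmethyl)succinate, then reduce the diester with LiAlH4 to diol 7. This splits cleavage and reduction into two steps.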